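Late in both runs the slope of ln g, where g is the share of the G charge still present, shows what the flask is doing.

| flask | G | L | time |
|---|---|---|---|
| west | 200 mM | 4.00 mM |  |
| east | 200 mM | 2.00 mM |  |
| north-east | 400 mM | 2.00 mM | 9.0 min |

| run | time / min | [G] / mM |
|---|---|---|
| west run | 0.36 | 182.8 |
| west run | 0.62 | 172.2 |
| west run | 1.1 | 153.9 |
| west run | 1.8 | 132.9 |
| west run | 3.1 | 108.4 |
| west run | 5.3 | 81.3 |
| west run | 9.0 | 59.8 |
| east run | 0.36 | 189.1 |
| east run | 0.62 | 181.3 |
| east run | 1.1 | 170.8 |
| east run | 1.8 | 158.2 |
| east run | 3.1 | 136.6 |
| east run | 5.3 | 114.1 |
| east run | 9.0 | 89.9 |

(standard deviation of a reading: 0.6 mM)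

- Overall: G -> Z, with L as catalyst.
- Constant volume, constant temperature.
- Bound and free are read together.
- An order is taken over about fifteen percent of the charge, up and down.

1. how the opening rate goes with [L] round the charge of the west run: the exponent of the rate at two percent of G gone to Z
2. G in the north-east run at 9.0 min, as a share of the G charged

Between 5.3 min and 9.0 min that slope has size 0.0830 min⁻¹ in the west run and 0.0644 min⁻¹ in the east run. The west run holds twice the L, yet its slope is 1.29 times the east one, less than the ratio of the L charges. The first readings give opening losses of 47.8 mM min⁻¹ and 30.3 mM min⁻¹, a ratio of 1.58.

These numbers fit a proportional catalyst if the slope is a sum, one part proportional to L and one part free of it. Carried back to zero L, the two slopes give a reading of the L-free loss constant, the first-order rate constant with which G disappears without help from L: 0.0458 min⁻¹. Subtracting this loss from the opening losses gives an exponent in L of 0.871, which is read here as close to first order.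

By 9.0 min the L-free path by itself leaves a share 66.2%, while the east run shows 45.0%. The north-east flask has the same L. Assuming its catalyst takes the same amount of G, an assumption no run tests, that amount is half the share at the larger charge, and the reckoning gives 55.6%.

The forecast, different from this reckoning, gave an exponent of 0.7 and a share of 33%, with “true second order in G as the leading reading” as its starting point. The flask gives an exponent of 1.0 and a share of 53.4%.

    L + G ⇌ LG, settled at all times (60.30 L mol⁻¹)
    LG ⇌ Z + L (11.10 min⁻¹, 160.8 L mol⁻¹ min⁻¹)
    G → Gu (0.05190 min⁻¹)
    LG → Dz + G (0.3996 min⁻¹)

The reaction of G to Gu is the main reason for the fall of G in the north-east run: removing that step raises the share by 33 percentage points. The constant 0.0458 min⁻¹ also reckons that changed north-east run from the east readings. Dividing the L-free survival out of the east share leaves 68.0%, the east survival against the catalysed route by itself. Under the same assumption as before, the share that route removes at the doubled charge is half the east one. This estimate gives 84.0%, and the north-east run without G to Gu holds 86.8%.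

(All runs are calculated from invented constants; scatter was added.)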